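The route hinges on disconnecting the Z‑alkene C1'=C2', which lies between the oxygen on C6 of the lactone ring (O1, C2–C6) and the hydroxyl on C4' of the side chain, a 1,5‑diol pattern. Bridging these two oxygens with a diisopropylsilylene unit lets ring‑closing metathesis form C1'=C2' while closing an eight‑membered 1,3‑dioxa‑2‑silacyclooct‑5‑ene, whose size allows only the cis olefin. The metathesis substrate is the mixed silyl bis‑ether of an (S)‑vinyl carbinol carrying a Z‑allylic silyl ether (future C2–C5) and an (R)‑homoallylic alcohol holding C6' and C8' as TBS ethers. All protecting groups are silicon‑based, so one fluoride step and one oxidative lactonisation finish the synthesis.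

Key step: step 12

Remark: TBS = tert‑butyldimethylsilyl; the target is 6S, 1'Z, 4'R, 6'S, 8'R (4',6'‑syn, 6',8'‑anti); (−)‑Ipc2B(allyl) is the borane derived from (+)‑α‑pinene and (+)‑Ipc2B(allyl) that from (−)‑α‑pinene, both assumed to be bought as solutions.

**Step 1**
Reactants: 1 (S)‑epichlorohydrin; 2 tert‑butyldimethyl(prop‑2‑yn‑1‑yloxy)silane
Product: 3 (2S)‑6‑(TBSO)‑1‑chlorohex‑4‑yn‑2‑ol
Conditions: 2, n‑BuLi, THF, −78 °C; BF3·OEt2; then 1, −78 °C; aq NH4Cl
Reagents that add atoms: none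
Why: Lewis‑acid‑promoted alkynylation of a terminal epoxide (Yamaguchi–Hirao conditions): the lithium acetylide of 2, activated by BF3, should open the oxirane of 1 only at its unsubstituted carbon, leaving the C–Cl bond, the silyl ether and the stereocentre (the future C6) untouched.

**Step 2**
Reactants: 3 (2S)‑6‑(TBSO)‑1‑chlorohex‑4‑yn‑2‑ol
Product: 4 (2S,4Z)‑6‑(TBSO)‑1‑chlorohex‑4‑en‑2‑ol
Conditions: H2 (1 atm), Pd/CaCO3 poisoned with Pb(OAc)2 (Lindlar catalyst), quinoline, EtOAc, rt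
Reagents that add atoms: none
Why: Lindlar semihydrogenation delivers H2 syn to the alkyne on poisoned palladium and stops at the Z‑alkene (the future C3=C4), and it is placed here, before any terminal alkene exists, so that nothing else in the molecule can be reduced.

**Step 3**
Reactants: 4 (2S,4Z)‑6‑(TBSO)‑1‑chlorohex‑4‑en‑2‑ol
Product: 6 (3S,5Z)‑7‑(TBSO)hepta‑1,5‑dien‑3‑ol, via terminal epoxide 5 (not isolated)
Conditions: Me3S+ I− (4 equiv), n‑BuLi (3.9 equiv), THF, −20 °C; then 4, −20 °C → rt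
Reagents that add atoms: trimethylsulfonium iodide, C[S+](C)C.[I-]
Why: Excess dimethylsulfonium methylide first closes the chlorohydrin to epoxide 5 (intramolecular Williamson reaction), then opens it at CH2, and the sulfonium alkoxide so formed eliminates Me2S on deprotonation, a known one‑carbon homologation of a terminal epoxide to an allylic alcohol that does not touch the carbinol centre, which therefore stays S.

**Step 4**
Reactants: 7 3‑phenylpropanal
Product: 8 (3R)‑1‑phenylhex‑5‑en‑3‑ol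
Conditions: (−)‑Ipc2B(allyl), Et2O, −78 °C; then NaOH, H2O2, 0 °C → rt
Reagents that add atoms: (−)‑B‑allyldiisopinocampheylborane, C=CCB([C@@H]1C[C@@H]2C[C@H]([C@H]1C)C2(C)C)[C@@H]1C[C@@H]2C[C@H]([C@H]1C)C2(C)C
Why: Brown asymmetric allylboration: the allyl group is transferred through a chair‑like six‑membered transition state in which the isopinocampheyl groups of this borane expose the Si face of the aldehyde, which should set C8' as R.

**Step 5**
Reactants: 8 (3R)‑1‑phenylhex‑5‑en‑3‑ol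
Product: 9 tert‑butyldimethyl{[(3R)‑1‑phenylhex‑5‑en‑3‑yl]oxy}silane
Conditions: TBSCl, imidazole, DMF, rt
Reagents that add atoms: tert‑butyldimethylsilyl chloride, CC(C)(C)[Si](C)(C)Cl
Why: Imidazole‑promoted silylation of a secondary alcohol masks the C8' hydroxyl for the chain extension without affecting the stereocentre.

**Step 6**
Reactants: 9 tert‑butyldimethyl{[(3R)‑1‑phenylhex‑5‑en‑3‑yl]oxy}silane
Product: 10 (3R)‑3‑(TBSO)‑5‑phenylpentanal
Conditions: O3, CH2Cl2, −78 °C (to first blue colour); PPh3, −78 °C → rt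
Reagents that add atoms: ozone, [O-][O+]=O
Why: Ozonolysis with reductive work‑up cleaves the terminal alkene far faster than ozone attacks the phenyl ring, and the neutral PPh3 work‑up should give the β‑silyloxy aldehyde without β‑elimination.

**Step 7**
Reactants: 10 (3R)‑3‑(TBSO)‑5‑phenylpentanal
Product: 11 (4R,6R)‑6‑(TBSO)‑8‑phenyloct‑1‑en‑4‑ol
Conditions: (+)‑Ipc2B(allyl), Et2O, −78 °C; then NaOH, H2O2, 0 °C → rt
Reagents that add atoms: (+)‑B‑allyldiisopinocampheylborane, C=CCB([C@H]1C[C@H]2C[C@@H]([C@@H]1C)C2(C)C)[C@H]1C[C@H]2C[C@@H]([C@@H]1C)C2(C)C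
Why: Brown asymmetric allylboration under reagent control: this borane attacks the Re face through the chair transition state and should set the new carbinol (C6') anti to the C8' silyl ether, the β‑silyloxy group exerting only a weak bias of its own.

**Step 8**
Reactants: 11 (4R,6R)‑6‑(TBSO)‑8‑phenyloct‑1‑en‑4‑ol
Product: 12 (4R,6R)‑4,6‑bis(TBSO)‑8‑phenyloct‑1‑ene
Conditions: TBSOTf, 2,6‑lutidine, CH2Cl2, −78 → 0 °C
Reagents that add atoms: tert‑butyldimethylsilyl triflate, CC(C)(C)[Si](C)(C)OS(=O)(=O)C(F)(F)F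
Why: Silylation with the silyl triflate and a hindered pyridine base protects the more encumbered secondary alcohol quickly at low temperature and leaves the stereocentres and the alkene untouched.

**Step 9**
Reactants: 12 (4R,6R)‑4,6‑bis(TBSO)‑8‑phenyloct‑1‑ene
Product: 13 (3S,5R)‑3,5‑bis(TBSO)‑7‑phenylheptanal
Conditions: O3, CH2Cl2, −78 °C (to first blue colour); PPh3, −78 °C → rt
Reagents that add atoms: ozone, [O-][O+]=O
Why: Ozonolysis with reductive work‑up again converts only the terminal alkene into the aldehyde (C4') under neutral conditions that should spare both silyl ethers and the phenyl ring.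

**Step 10**
Reactants: 13 (3S,5R)‑3,5‑bis(TBSO)‑7‑phenylheptanal
Product: 14 (4R,6R,8R)‑6,8‑bis(TBSO)‑10‑phenyldec‑1‑en‑4‑ol (C6 is the 6'S centre of the target; its descriptor reads R here only because C4 carries a free hydroxyl)
Conditions: (+)‑Ipc2B(allyl), Et2O, −78 °C; then NaOH, H2O2, 0 °C → rt
Reagents that add atoms: (+)‑B‑allyldiisopinocampheylborane, C=CCB([C@H]1C[C@H]2C[C@@H]([C@@H]1C)C2(C)C)[C@H]1C[C@H]2C[C@@H]([C@@H]1C)C2(C)C
Why: Brown asymmetric allylboration with the same Re‑face‑selective borane should set C4' syn to C6' by reagent control and delivers the free homoallylic alcohol needed for the tether.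

**Step 11**
Reactants: 6 (3S,5Z)‑7‑(TBSO)hepta‑1,5‑dien‑3‑ol; 15 dichlorodiisopropylsilane; 14 (4R,6R,8R)‑6,8‑bis(TBSO)‑10‑phenyldec‑1‑en‑4‑ol
Product: 17 {[(4R,6S,8R)‑6,8‑bis(TBSO)‑10‑phenyldec‑1‑en‑4‑yl]oxy}{[(3S,5Z)‑7‑(TBSO)hepta‑1,5‑dien‑3‑yl]oxy}diisopropylsilane, via chlorosilane 16 (not isolated)
Conditions: 15 (1.0 equiv), imidazole, CH2Cl2, 0 °C, slow addition of 6 (1.0 equiv); then 14 (0.8 equiv), imidazole, DMAP (cat.), CH2Cl2–DMF, rt
Reagents that add atoms: none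
Why: Sequential nucleophilic substitution at silicon (mixed silaketal formation): the first Si–Cl of 15 reacts far faster than the hindered alkoxychlorosilane 16, so the two different secondary alcohols can be introduced one after the other without touching a stereocentre.

**Step 12**
Reactants: 17 the mixed diisopropylsilylene bis‑ether
Product: 18 (4S,5Z,8R)‑8‑[(2S,4R)‑2,4‑bis(TBSO)‑6‑phenylhexyl]‑4‑[(2Z)‑4‑(TBSO)but‑2‑en‑1‑yl]‑2,2‑diisopropyl‑1,3‑dioxa‑2‑silacyclooct‑5‑ene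
Conditions: RuCl2(H2IMes)(PCy3)(=CHPh) (second‑generation Grubbs catalyst, 10 mol %), 1,4‑benzoquinone (10 mol %), CH2Cl2 (0.002 M), 40 °C, Ar sparge
Reagents that add atoms: none
Why: After loss of PCy3 the ruthenium benzylidene exchanges with the unhindered allyl terminus at C2' by [2+2] cycloaddition and cycloreversion, and the resulting alkylidene adds across the C6 vinyl group within the same molecule, so that collapse of the ruthenacyclobutane releases the ring and, overall, ethylene. The closest known reaction type is temporary silicon‑tethered ring‑closing metathesis of a mixed bis‑alkoxysilane of an allylic and a homoallylic alcohol. The one ring formed, the eight‑membered 1,3‑dioxa‑2‑silacyclooct‑5‑ene (O–Si–O–C6–C1'=C2'–C3'–C4'), closes by metathesis between the two terminal alkene carbons so that the new double bond is endocyclic, helped by the long Si–O bonds and by the two isopropyl groups on silicon, which favour the folded conformer. No stereocentre is created; the only new stereo‑element, the geometry of C1'=C2', is fixed as Z because an eight‑membered ring cannot hold a trans alkene, and C6 and C4' are not touched. The step needs site selectivity for the two monosubstituted alkenes over the internal C3=C4 alkene; this is secured by the faster loading of terminal olefins, by the bulky allylic OTBS group next to the 1,2‑disubstituted alkene, by the fact that its engagement would require a nine‑membered ring or a cyclobutene, and by high dilution with removal of ethylene, which suppresses oligomerisation.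

**Step 13**
Reactants: 18 the cyclic silaketal
Product: 19 (2Z,5S,6Z,9R,11S,13R)‑15‑phenylpentadeca‑2,6‑diene‑1,5,9,11,13‑pentaol
Conditions: HF·pyridine (excess), pyridine, THF, 0 °C → rt
Reagents that add atoms: none
Why: Fluoride‑driven desilylation: formation of strong Si–F bonds should cleave the primary and both secondary TBS ethers and the dialkoxysilane tether in one operation under buffered conditions that spare the two allylic carbinols and both Z‑alkenes.

**Step 14**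
Reactants: 19 the pentaol
Product: 22 (6S)‑6‑[(1Z,4R,6S,8R)‑4,6,8‑trihydroxy‑10‑phenyldec‑1‑en‑1‑yl]‑5,6‑dihydro‑2H‑pyran‑2‑one, via hydroxy enal 20 (not isolated), via lactol 21 (not isolated)
Conditions: TEMPO (0.2 equiv), PhI(OAc)2 (2.5 equiv), CH2Cl2–MeCN, rt
Reagents that add atoms: none
Why: TEMPO/PhI(OAc)2 oxoammonium oxidation is much faster for the unhindered primary allylic alcohol than for secondary carbinols; the Z‑enal 20 is held next to the C6 hydroxyl, closes to lactol 21, and this is oxidised again to the α,β‑unsaturated δ‑lactone without touching any stereocentre.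

**Compound list**
1 | (S)‑epichlorohydrin, (2S)‑2‑(chloromethyl)oxirane | ClC[C@@H]1CO1 | starting material
2 | tert‑butyldimethyl(prop‑2‑yn‑1‑yloxy)silane | C#CCO[Si](C)(C)C(C)(C)C | starting material
3 | (2S)‑6‑(TBSO)‑1‑chlorohex‑4‑yn‑2‑ol | ClC[C@@H](O)CC#CCO[Si](C)(C)C(C)(C)C | intermediate
4 | (2S,4Z)‑6‑(TBSO)‑1‑chlorohex‑4‑en‑2‑ol | ClC[C@@H](O)C/C=C\CO[Si](C)(C)C(C)(C)C | intermediate
5 | (2S)‑2‑[(2Z)‑4‑(TBSO)but‑2‑en‑1‑yl]oxirane (formed in the flask) | CC(C)(C)[Si](C)(C)OC/C=C\C[C@H]1CO1 | intermediate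
6 | (3S,5Z)‑7‑(TBSO)hepta‑1,5‑dien‑3‑ol | C=C[C@@H](O)C/C=C\CO[Si](C)(C)C(C)(C)C | intermediate
7 | 3‑phenylpropanal | O=CCCc1ccccc1 | starting material
8 | (3R)‑1‑phenylhex‑5‑en‑3‑ol | C=CC[C@H](O)CCc1ccccc1 | intermediate
9 | tert‑butyldimethyl{[(3R)‑1‑phenylhex‑5‑en‑3‑yl]oxy}silane | C=CC[C@H](O[Si](C)(C)C(C)(C)C)CCc1ccccc1 | intermediate
10 | (3R)‑3‑(TBSO)‑5‑phenylpentanal | O=CC[C@H](O[Si](C)(C)C(C)(C)C)CCc1ccccc1 | intermediate
11 | (4R,6R)‑6‑(TBSO)‑8‑phenyloct‑1‑en‑4‑ol | C=CC[C@@H](O)C[C@H](O[Si](C)(C)C(C)(C)C)CCc1ccccc1 | intermediate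
12 | (4R,6R)‑4,6‑bis(TBSO)‑8‑phenyloct‑1‑ene | C=CC[C@@H](O[Si](C)(C)C(C)(C)C)C[C@H](O[Si](C)(C)C(C)(C)C)CCc1ccccc1 | intermediate
13 | (3S,5R)‑3,5‑bis(TBSO)‑7‑phenylheptanal | O=CC[C@@H](O[Si](C)(C)C(C)(C)C)C[C@H](O[Si](C)(C)C(C)(C)C)CCc1ccccc1 | intermediate
14 | (4R,6R,8R)‑6,8‑bis(TBSO)‑10‑phenyldec‑1‑en‑4‑ol | C=CC[C@@H](O)C[C@@H](O[Si](C)(C)C(C)(C)C)C[C@H](O[Si](C)(C)C(C)(C)C)CCc1ccccc1 | intermediate
15 | dichlorodiisopropylsilane | CC(C)[Si](Cl)(Cl)C(C)C | starting material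
16 | chloro{[(3S,5Z)‑7‑(TBSO)hepta‑1,5‑dien‑3‑yl]oxy}diisopropylsilane (formed in the flask) | C=C[C@@H](O[Si](Cl)(C(C)C)C(C)C)C/C=C\CO[Si](C)(C)C(C)(C)C | intermediate
17 | {[(4R,6S,8R)‑6,8‑bis(TBSO)‑10‑phenyldec‑1‑en‑4‑yl]oxy}{[(3S,5Z)‑7‑(TBSO)hepta‑1,5‑dien‑3‑yl]oxy}diisopropylsilane | CC(C)(C)[Si](C)(C)OC/C=C\C[C@@H](C=C)O[Si](C(C)C)(C(C)C)O[C@H](CC=C)C[C@@H](O[Si](C)(C)C(C)(C)C)C[C@H](O[Si](C)(C)C(C)(C)C)CCc1ccccc1 | intermediate
18 | (4S,5Z,8R)‑8‑[(2S,4R)‑2,4‑bis(TBSO)‑6‑phenylhexyl]‑4‑[(2Z)‑4‑(TBSO)but‑2‑en‑1‑yl]‑2,2‑diisopropyl‑1,3‑dioxa‑2‑silacyclooct‑5‑ene | CC(C)(C)[Si](C)(C)OC/C=C\C[C@H]1/C=C\C[C@H](C[C@@H](O[Si](C)(C)C(C)(C)C)C[C@H](O[Si](C)(C)C(C)(C)C)CCc2ccccc2)O[Si](C(C)C)(C(C)C)O1 | intermediate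
19 | (2Z,5S,6Z,9R,11S,13R)‑15‑phenylpentadeca‑2,6‑diene‑1,5,9,11,13‑pentaol | OC/C=C\C[C@H](O)/C=C\C[C@@H](O)C[C@@H](O)C[C@H](O)CCc1ccccc1 | intermediate
20 | (2Z,5S,6Z,9R,11S,13R)‑5,9,11,13‑tetrahydroxy‑15‑phenylpentadeca‑2,6‑dienal (formed in the flask) | O=C/C=C\C[C@H](O)/C=C\C[C@@H](O)C[C@@H](O)C[C@H](O)CCc1ccccc1 | intermediate
21 | (6S)‑6‑[(1Z,4R,6S,8R)‑4,6,8‑trihydroxy‑10‑phenyldec‑1‑en‑1‑yl]‑5,6‑dihydro‑2H‑pyran‑2‑ol, both anomers (formed in the flask) | OC1C=CC[C@@H](/C=C\C[C@@H](O)C[C@@H](O)C[C@H](O)CCc2ccccc2)O1 | intermediate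
22 | (6S)‑6‑[(1Z,4R,6S,8R)‑4,6,8‑trihydroxy‑10‑phenyldec‑1‑en‑1‑yl]‑5,6‑dihydro‑2H‑pyran‑2‑one | O=C1C=CC[C@@H](/C=C\C[C@@H](O)C[C@@H](O)C[C@H](O)CCc2ccccc2)O1 | target

**Step count**
Total: 14 steps. Longest linear sequence: 11 steps (steps 4–14, from 3‑phenylpropanal); the allylic alcohol branch is 3 steps.

**Steps most likely to fail**

1. Step 12. Closure of the medium ring may be outrun by intermolecular metathesis (oligomerisation), or the alkylidene may engage the internal C3=C4 alkene, giving truncation or a nine‑membered ring. The fallback sets out from 14 and comes back to the route at 22; it makes the Z‑alkene by semihydrogenation of a C1'≡C2' alkyne and the lactone by metathesis of an acrylate.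
   - 14 is silylated (TBSOTf, 2,6‑lutidine) to the tris‑TBS decene F1.
   - Ozonolysis (O3; PPh3) gives the tris‑TBS nonanal F2.
   - Homologation with dimethyl (1‑diazo‑2‑oxopropyl)phosphonate (Ohira–Bestmann reagent, K2CO3, MeOH) gives the terminal decyne F3, whose new terminal carbon is C1'.
   - Lithiation (n‑BuLi, THF, −78 °C) and DMF give the ynal F4.
   - Brown allylboration with (−)‑Ipc2B(allyl) (Si face) sets C6 in the propargylic alcohol F5.
   - Lindlar semihydrogenation (H2, Pd/CaCO3 poisoned with Pb(OAc)2, quinoline, stopped after one equivalent) gives the Z‑dienol F6.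
   - Acryloyl chloride and iPr2NEt give the acrylate F7.
   - Ring‑closing metathesis with RuCl2(PCy3)2(=CHPh) (first‑generation Grubbs catalyst) closes the six‑membered ring to the tris‑TBS lactone F8.
   - HF·pyridine then removes the three silyl ethers to give 22.

2. Step 14. Chemoselectivity may be lost on the unprotected pentaol, with oxidation of a secondary carbinol (above all the allylic C6 hydroxyl before the lactol has formed) or an incomplete second oxidation. The fallback sets out from 18 and comes back at 22; it raises C2 to the acid level while every secondary oxygen is still silylated.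
   - The primary allylic TBS ether is cleaved selectively (HF·pyridine in excess pyridine, THF, 0 °C, short time) to the primary allylic alcohol F9.
   - TEMPO/PhI(OAc)2 in MeCN–H2O oxidises it through the enal F10 to the Z‑enoic acid F11.
   - HF·pyridine (excess) removes the tether and the two TBS ethers; the seco acid F12 so released lactonises (catalytic pyridinium p‑toluenesulfonate if needed) to 22.

3. Step 11. Exchange at silicon may give symmetrical bis‑ethers, the chlorosilane may hydrolyse, or the second substitution at the hindered silicon may stall. The fallback sets out from 6 and comes back at 17; it introduces the two alcohols through a stable Si–H intermediate.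
   - 6 is silylated with chlorodiisopropylsilane and imidazole to the hydridosilyl ether F13, which can be purified.
   - N‑Bromosuccinimide (CH2Cl2, 0 °C) converts Si–H into the bromosilane F14 in the flask.
   - Addition of 14 with imidazole and DMAP (cat.) gives 17.

**Further compounds**
F1 | step 12 | (4R,6S,8R)‑4,6,8‑tris(TBSO)‑10‑phenyldec‑1‑ene | C=CC[C@@H](O[Si](C)(C)C(C)(C)C)C[C@@H](O[Si](C)(C)C(C)(C)C)C[C@H](O[Si](C)(C)C(C)(C)C)CCc1ccccc1
F2 | step 12 | (3S,5S,7R)‑3,5,7‑tris(TBSO)‑9‑phenylnonanal | O=CC[C@@H](O[Si](C)(C)C(C)(C)C)C[C@@H](O[Si](C)(C)C(C)(C)C)C[C@H](O[Si](C)(C)C(C)(C)C)CCc1ccccc1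
F3 | step 12 | (4R,6S,8R)‑4,6,8‑tris(TBSO)‑10‑phenyldec‑1‑yne | C#CC[C@@H](O[Si](C)(C)C(C)(C)C)C[C@@H](O[Si](C)(C)C(C)(C)C)C[C@H](O[Si](C)(C)C(C)(C)C)CCc1ccccc1
F4 | step 12 | (5R,7S,9R)‑5,7,9‑tris(TBSO)‑11‑phenylundec‑2‑ynal | O=CC#CC[C@@H](O[Si](C)(C)C(C)(C)C)C[C@@H](O[Si](C)(C)C(C)(C)C)C[C@H](O[Si](C)(C)C(C)(C)C)CCc1ccccc1
F5 | step 12 | (4S,8R,10S,12R)‑8,10,12‑tris(TBSO)‑14‑phenyltetradec‑1‑en‑5‑yn‑4‑ol | C=CC[C@H](O)C#CC[C@@H](O[Si](C)(C)C(C)(C)C)C[C@@H](O[Si](C)(C)C(C)(C)C)C[C@H](O[Si](C)(C)C(C)(C)C)CCc1ccccc1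
F6 | step 12 | (4S,5Z,8R,10S,12R)‑8,10,12‑tris(TBSO)‑14‑phenyltetradeca‑1,5‑dien‑4‑ol | C=CC[C@H](O)/C=C\C[C@@H](O[Si](C)(C)C(C)(C)C)C[C@@H](O[Si](C)(C)C(C)(C)C)C[C@H](O[Si](C)(C)C(C)(C)C)CCc1ccccc1
F7 | step 12 | (4S,5Z,8R,10S,12R)‑8,10,12‑tris(TBSO)‑14‑phenyltetradeca‑1,5‑dien‑4‑yl prop‑2‑enoate | C=CC[C@H](OC(=O)C=C)/C=C\C[C@@H](O[Si](C)(C)C(C)(C)C)C[C@@H](O[Si](C)(C)C(C)(C)C)C[C@H](O[Si](C)(C)C(C)(C)C)CCc1ccccc1
F8 | step 12 | (6S)‑6‑[(1Z,4R,6S,8R)‑4,6,8‑tris(TBSO)‑10‑phenyldec‑1‑en‑1‑yl]‑5,6‑dihydro‑2H‑pyran‑2‑one | O=C1C=CC[C@@H](/C=C\C[C@@H](O[Si](C)(C)C(C)(C)C)C[C@@H](O[Si](C)(C)C(C)(C)C)C[C@H](O[Si](C)(C)C(C)(C)C)CCc2ccccc2)O1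
F9 | step 14 | (2Z)‑4‑{(4S,5Z,8R)‑8‑[(2S,4R)‑2,4‑bis(TBSO)‑6‑phenylhexyl]‑2,2‑diisopropyl‑1,3‑dioxa‑2‑silacyclooct‑5‑en‑4‑yl}but‑2‑en‑1‑ol | OC/C=C\C[C@H]1/C=C\C[C@H](C[C@@H](O[Si](C)(C)C(C)(C)C)C[C@H](O[Si](C)(C)C(C)(C)C)CCc2ccccc2)O[Si](C(C)C)(C(C)C)O1
F10 | step 14 | (2Z)‑4‑{(4S,5Z,8R)‑8‑[(2S,4R)‑2,4‑bis(TBSO)‑6‑phenylhexyl]‑2,2‑diisopropyl‑1,3‑dioxa‑2‑silacyclooct‑5‑en‑4‑yl}but‑2‑enal | O=C/C=C\C[C@H]1/C=C\C[C@H](C[C@@H](O[Si](C)(C)C(C)(C)C)C[C@H](O[Si](C)(C)C(C)(C)C)CCc2ccccc2)O[Si](C(C)C)(C(C)C)O1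
F11 | step 14 | (2Z)‑4‑{(4S,5Z,8R)‑8‑[(2S,4R)‑2,4‑bis(TBSO)‑6‑phenylhexyl]‑2,2‑diisopropyl‑1,3‑dioxa‑2‑silacyclooct‑5‑en‑4‑yl}but‑2‑enoic acid | OC(=O)/C=C\C[C@H]1/C=C\C[C@H](C[C@@H](O[Si](C)(C)C(C)(C)C)C[C@H](O[Si](C)(C)C(C)(C)C)CCc2ccccc2)O[Si](C(C)C)(C(C)C)O1
F12 | step 14 | (2Z,5S,6Z,9R,11S,13R)‑5,9,11,13‑tetrahydroxy‑15‑phenylpentadeca‑2,6‑dienoic acid | OC(=O)/C=C\C[C@H](O)/C=C\C[C@@H](O)C[C@@H](O)C[C@H](O)CCc1ccccc1
F13 | step 11 | {[(3S,5Z)‑7‑(TBSO)hepta‑1,5‑dien‑3‑yl]oxy}diisopropylsilane | C=C[C@@H](O[SiH](C(C)C)C(C)C)C/C=C\CO[Si](C)(C)C(C)(C)C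
F14 | step 11 | bromo{[(3S,5Z)‑7‑(TBSO)hepta‑1,5‑dien‑3‑yl]oxy}diisopropylsilane | C=C[C@@H](O[Si](Br)(C(C)C)C(C)C)C/C=C\CO[Si](C)(C)C(C)(C)C
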